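The upper pyran ring is opened at C4–C4a. The upper C4 methine is doubly benzylic: it sits between C4a of the upper phloroglucinol A ring and C8′ of the catechin A ring, so a C4 cation is strongly stabilised by O1′ and the 5′,7′-oxygens. In one operation, acid ionises either C4 epimer of an open-chain carbinol and the tethered 3,5-bis(benzyloxy)phenyl ether closes ring C through its ortho carbon, forming C4–C4a and setting C4 trans to the C3 benzyloxy group. The precursor is a perbenzylated 8-catechinyl carbinol whose C2 aryl ether and C3 benzyl ether centres come from (R)-glyceraldehyde acetonide.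

Key step: step 12

Assumptions and remarks on the chemistry:
- 3,5-Bis(benzyloxy)phenol is taken as a purchasable reagent.
- Flavan numbering (C2, C3, C4, C4a, C8a; primed locants for the catechin unit) is used for the open-chain intermediates as well.
- The upper unit of the target is 2,3-cis-3,4-trans (2R,3R,4R) and the lower unit is (2R,3S)-catechin. The C2 aryl ether oxygen must therefore stand syn to the C3 oxygen. Felkin–Anh addition to glyceraldehyde acetonide gives the anti carbinol, so the aryl ether is installed with inversion (Mitsunobu). An O-arylation that retains the carbinol configuration would lead from the anti carbinol into the 2,3-trans series.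

Step 1
Reactants: 1 5-bromobenzene-1,2,3-triol
Product: 2 5-bromo-1,2,3-tris(benzyloxy)benzene
Conditions: BnBr (3.3 equiv), K2CO3, DMF, rt → 50 °C, N2
Reagents that add atoms: benzyl bromide, BrCc1ccccc1
Why: Williamson etherification of the three phenols under carbonate base is routine and the aryl bromide is inert to it.

Step 2
Reactants: 2 5-bromo-1,2,3-tris(benzyloxy)benzene; 3 (R)-glyceraldehyde acetonide
Product: 5 (S)-[(R)-2,2-dimethyl-1,3-dioxolan-4-yl][3,4,5-tris(benzyloxy)phenyl]methanol (anti carbinol), via arylmagnesium bromide 4 (not isolated)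
Conditions: Mg, I2 (cat.), THF, reflux; then 3, THF, −78 → −40 °C; aq. NH4Cl
Reagents that add atoms: none
Why: Grignard addition to the α-alkoxy aldehyde under Felkin–Anh (non-chelation) control should favour the anti (1S) carbinol, the new centre being set by the dioxolane stereocentre (later C3); the minor syn epimer is removed by chromatography.

Step 3
Reactants: 5 anti carbinol; 6 3,5-bis(benzyloxy)phenol
Product: 7 (R)-4-{(R)-[3,5-bis(benzyloxy)phenoxy][3,4,5-tris(benzyloxy)phenyl]methyl}-2,2-dimethyl-1,3-dioxolane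
Conditions: PPh3, DIAD, toluene, 0 °C → rt
Reagents that add atoms: none
Why: Mitsunobu etherification displaces the activated benzylic oxygen by the phenol in an SN2 sense, so the carbinol centre is inverted to the (R) aryl ether (later C2), syn to the dioxolane oxygen as the 2,3-cis upper unit requires.

Step 4
Reactants: 7 aryl ether acetonide
Product: 8 (2R,3R)-3-[3,5-bis(benzyloxy)phenoxy]-3-[3,4,5-tris(benzyloxy)phenyl]propane-1,2-diol
Conditions: AcOH/THF/H2O (3:1:1), 50 °C
Reagents that add atoms: none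
Why: Acid-catalysed acetal hydrolysis frees the terminal 1,2-diol, while the benzyl ethers and the benzylic aryl ether, which does not ionise in dilute acetic acid, stay intact.

Step 5
Reactants: 8 diol
Product: 9 (4R)-4-{(R)-[3,5-bis(benzyloxy)phenoxy][3,4,5-tris(benzyloxy)phenyl]methyl}-2-phenyl-1,3-dioxolane (both acetal epimers)
Conditions: PhCH(OMe)2, CSA (cat.), CH2Cl2, rt; Et3N quench
Reagents that add atoms: benzaldehyde dimethyl acetal, COC(OC)c1ccccc1
Why: Acid-catalysed transacetalisation converts the 1,2-diol into the five-membered benzylidene acetal; the new acetal centre is not controlled and need not be, since it becomes a CH2 group in the next step.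

Step 6
Reactants: 9 benzylidene acetal
Product: 10 (2R,3R)-2-(benzyloxy)-3-[3,5-bis(benzyloxy)phenoxy]-3-[3,4,5-tris(benzyloxy)phenyl]propan-1-ol
Conditions: DIBAL-H (3 equiv), CH2Cl2, −20 → 0 °C; Rochelle salt work-up
Reagents that add atoms: none
Why: In this regioselective reductive acetal opening, DIBAL-H coordinates the less hindered primary oxygen and cleaves that C–O bond, so hydride delivery leaves the benzyl group on the secondary oxygen (later C3) and frees the primary alcohol.

Step 7
Reactants: 10 primary alcohol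
Product: 11 (2S,3R)-2-(benzyloxy)-3-[3,5-bis(benzyloxy)phenoxy]-3-[3,4,5-tris(benzyloxy)phenyl]propanal
Conditions: Dess–Martin periodinane, CH2Cl2, 0 °C → rt; used crude at once
Reagents that add atoms: none
Why: Dess–Martin oxidation is non-basic, so the α-benzyloxy β-aryloxy aldehyde should form without epimerisation at the α-carbon (later C3) or β-elimination of the aryloxide.

Step 8
Reactants: 12 (+)-catechin
Product: 13 5,7,3′,4′-tetra-O-benzyl-(+)-catechin
Conditions: BnBr (4.4 equiv), K2CO3, DMF, 0 °C → rt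
Reagents that add atoms: benzyl bromide, BrCc1ccccc1
Why: Williamson etherification with carbonate base benzylates only the four phenols and leaves the less acidic 3-OH and both stereocentres untouched.

Step 9
Reactants: 13 tetra-O-benzylcatechin
Product: 14 8-bromo-5,7,3′,4′-tetra-O-benzyl-(+)-catechin
Conditions: NBS (1.0 equiv), CH2Cl2, −78 °C → rt
Reagents that add atoms: N-bromosuccinimide, O=C1CCC(=O)N1Br
Why: Electrophilic aromatic bromination of the phloroglucinol-type A ring with NBS is established to occur selectively at C8 of tetra-O-benzyl flavan-3-ols.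

Step 10
Reactants: 14 8-bromo-tetra-O-benzylcatechin
Product: 15 8-bromo-3,5,7,3′,4′-penta-O-benzyl-(+)-catechin
Conditions: NaH, BnBr, DMF, 0 °C → rt
Reagents that add atoms: benzyl bromide, BrCc1ccccc1
Why: Williamson etherification of the secondary alkoxide with benzyl bromide leaves the aryl bromide and both stereocentres unaffected.

Step 11
Reactants: 15 8-bromo-penta-O-benzylcatechin; 11 aldehyde
Product: 17 (1RS,2R,3R)-2-(benzyloxy)-3-[3,5-bis(benzyloxy)phenoxy]-1-(3,5,7,3′,4′-penta-O-benzylcatechin-8-yl)-3-[3,4,5-tris(benzyloxy)phenyl]propan-1-ol (C4 epimer mixture), via 8-lithio-penta-O-benzylcatechin 16 (not isolated)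
Conditions: 15 (1.4 equiv), n-BuLi (1.3 equiv), THF, −78 °C; then 11, −78 °C; aq. NH4Cl; Et3N-deactivated silica
Reagents that add atoms: none
Why: Bromine–lithium exchange gives a 2,6-dialkoxyaryllithium, a weakly basic nucleophile that should add 1,2 to the aldehyde at −78 °C faster than it enolises it; the new C4 carbinol centre forms as a mixture, which does not matter because it is erased in step 12.

Step 12
Reactants: 17 aryl ether carbinol (C4 epimer mixture)
Product: 19 undeca-O-benzyl-epigallocatechin-(4β→8)-catechin, via C4 benzylic cation 18 (not isolated)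
Conditions: TMSOTf (0.1 equiv), CH2Cl2 (0.005 M), −78 → −40 °C; Et3N quench
Reagents that add atoms: none
Why: Acid ionises the C4 hydroxyl of either epimer to the same planar cation 18, delocalised over the catechin A ring as a quinone-methide-type oxocarbenium ion (O1′, 5′-OBn, 7′-OBn), and the tethered 3,5-bis(benzyloxy)phenyl ether attacks through the ring carbon ortho to the ether oxygen and para to a benzyloxy group, then rearomatises by proton loss, which regenerates the acid. This is an intramolecular Friedel–Crafts alkylation by a stabilised benzylic cation, the reaction type used for 4-arylchromans and, intermolecularly, for benzylated proanthocyanidins. Ring C closes in a six-membered mode that is exo with respect to the C4=C8′ π-system of the cation and takes the aromatic C4a–C8a bond into the ring (ortho-annulation); the two ortho carbons of the ether ring are equivalent, so no regiochemical question arises. C4 is the only new stereocentre and is substrate-controlled: in the half-chair transition state the C2 aryl is equatorial and the C3 benzyloxy group axial, and the catechinyl group takes the quasi-axial position anti to C3–OBn to avoid peri strain with the 5-benzyloxy group, which should give the 2,3-cis-3,4-trans (4R) product; reversibility of the alkylation under acid favours the same isomer. The step needs the phloroglucinol ether ring to win over the tribenzyloxyphenyl ring (which could only close a five-membered indane) and over intermolecular capture, and this is secured by the triple oxygen activation of the attacking carbon, the favourable six-membered closure, high dilution and low temperature.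

Step 13
Reactants: 19 undeca-O-benzyl dimer
Product: 20 epigallocatechin-(4β→8)-catechin (target)
Conditions: H2 (1 atm), Pd(OH)2/C, THF/MeOH/H2O (20:20:1), rt
Reagents that add atoms: none
Why: Catalytic hydrogenolysis cleaves all eleven benzyl ethers under neutral conditions that should leave the flavan C2–O1 bonds, the interflavan C4–C8′ bond and all five stereocentres untouched.

Compound list
1 | 5-bromobenzene-1,2,3-triol | Oc1cc(Br)cc(O)c1O | starting material
2 | 5-bromo-1,2,3-tris(benzyloxy)benzene | Brc1cc(OCc2ccccc2)c(OCc2ccccc2)c(OCc2ccccc2)c1 | intermediate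
3 | (R)-2,2-dimethyl-1,3-dioxolane-4-carbaldehyde ((R)-glyceraldehyde acetonide) | O=C[C@H]1COC(C)(C)O1 | starting material
4 | [3,4,5-tris(benzyloxy)phenyl]magnesium bromide | Br[Mg]c1cc(OCc2ccccc2)c(OCc2ccccc2)c(OCc2ccccc2)c1 | intermediate
5 | (S)-[(R)-2,2-dimethyl-1,3-dioxolan-4-yl][3,4,5-tris(benzyloxy)phenyl]methanol (anti carbinol) | O[C@@H](c1cc(OCc2ccccc2)c(OCc2ccccc2)c(OCc2ccccc2)c1)[C@H]1COC(C)(C)O1 | intermediate
6 | 3,5-bis(benzyloxy)phenol | Oc1cc(OCc2ccccc2)cc(OCc2ccccc2)c1 | starting material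
7 | (R)-4-{(R)-[3,5-bis(benzyloxy)phenoxy][3,4,5-tris(benzyloxy)phenyl]methyl}-2,2-dimethyl-1,3-dioxolane | c1ccccc1COc1cc(OCc3ccccc3)cc(c1)O[C@H](c1cc(OCc3ccccc3)c(OCc3ccccc3)c(OCc3ccccc3)c1)[C@H]1COC(C)(C)O1 | intermediate
8 | (2R,3R)-3-[3,5-bis(benzyloxy)phenoxy]-3-[3,4,5-tris(benzyloxy)phenyl]propane-1,2-diol | c1ccccc1COc1cc(OCc3ccccc3)cc(c1)O[C@H](c1cc(OCc3ccccc3)c(OCc3ccccc3)c(OCc3ccccc3)c1)[C@H](O)CO | intermediate
9 | (4R)-4-{(R)-[3,5-bis(benzyloxy)phenoxy][3,4,5-tris(benzyloxy)phenyl]methyl}-2-phenyl-1,3-dioxolane (both acetal epimers) | c1ccccc1COc1cc(OCc3ccccc3)cc(c1)O[C@H](c1cc(OCc3ccccc3)c(OCc3ccccc3)c(OCc3ccccc3)c1)[C@H]1COC(c3ccccc3)O1 | intermediate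
10 | (2R,3R)-2-(benzyloxy)-3-[3,5-bis(benzyloxy)phenoxy]-3-[3,4,5-tris(benzyloxy)phenyl]propan-1-ol | c1ccccc1COc1cc(OCc3ccccc3)cc(c1)O[C@H](c1cc(OCc3ccccc3)c(OCc3ccccc3)c(OCc3ccccc3)c1)[C@H](OCc3ccccc3)CO | intermediate
11 | (2S,3R)-2-(benzyloxy)-3-[3,5-bis(benzyloxy)phenoxy]-3-[3,4,5-tris(benzyloxy)phenyl]propanal | c1ccccc1COc1cc(OCc3ccccc3)cc(c1)O[C@H](c1cc(OCc3ccccc3)c(OCc3ccccc3)c(OCc3ccccc3)c1)[C@H](OCc3ccccc3)C=O | intermediate
12 | (+)-catechin, (2R,3S)-2-(3,4-dihydroxyphenyl)chroman-3,5,7-triol | O[C@H]1Cc2c(O)cc(O)cc2O[C@@H]1c1ccc(O)c(O)c1 | starting material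
13 | 5,7,3′,4′-tetra-O-benzyl-(+)-catechin | O[C@H]1Cc2c(OCc3ccccc3)cc(OCc3ccccc3)cc2O[C@@H]1c1ccc(OCc2ccccc2)c(OCc2ccccc2)c1 | intermediate
14 | 8-bromo-5,7,3′,4′-tetra-O-benzyl-(+)-catechin | O[C@H]1Cc2c(OCc3ccccc3)cc(OCc3ccccc3)c(Br)c2O[C@@H]1c1ccc(OCc2ccccc2)c(OCc2ccccc2)c1 | intermediate
15 | 8-bromo-3,5,7,3′,4′-penta-O-benzyl-(+)-catechin | Brc1c(OCc3ccccc3)cc(OCc3ccccc3)c2c1O[C@H](c1ccc(OCc3ccccc3)c(OCc3ccccc3)c1)[C@@H](OCc3ccccc3)C2 | intermediate
16 | 8-lithio-3,5,7,3′,4′-penta-O-benzyl-(+)-catechin | [Li]c1c(OCc3ccccc3)cc(OCc3ccccc3)c2c1O[C@H](c1ccc(OCc3ccccc3)c(OCc3ccccc3)c1)[C@@H](OCc3ccccc3)C2 | intermediate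
17 | (1RS,2R,3R)-2-(benzyloxy)-3-[3,5-bis(benzyloxy)phenoxy]-1-(3,5,7,3′,4′-penta-O-benzylcatechin-8-yl)-3-[3,4,5-tris(benzyloxy)phenyl]propan-1-ol (aryl ether carbinol, C4 epimer mixture) | c1ccccc1COc1cc(OCc3ccccc3)cc(c1)O[C@H](c1cc(OCc3ccccc3)c(OCc3ccccc3)c(OCc3ccccc3)c1)[C@H](OCc3ccccc3)C(O)c1c(OCc3ccccc3)cc(OCc3ccccc3)c2c1O[C@H](c1ccc(OCc3ccccc3)c(OCc3ccccc3)c1)[C@@H](OCc3ccccc3)C2 | intermediate
18 | C4 benzylic cation from 17 (quinone-methide-type oxocarbenium ion, triflate counter-ion) | c1ccccc1COc1cc(OCc3ccccc3)cc(c1)O[C@H](c1cc(OCc3ccccc3)c(OCc3ccccc3)c(OCc3ccccc3)c1)[C@H](OCc3ccccc3)[CH+]c1c(OCc3ccccc3)cc(OCc3ccccc3)c2c1O[C@H](c1ccc(OCc3ccccc3)c(OCc3ccccc3)c1)[C@@H](OCc3ccccc3)C2 | intermediate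
19 | undeca-O-benzyl-epigallocatechin-(4β→8)-catechin, upper unit (2R,3R,4R), lower unit (2R,3S) | c1ccccc1COc1cc(OCc3ccccc3)c2c(c1)O[C@H](c1cc(OCc3ccccc3)c(OCc3ccccc3)c(OCc3ccccc3)c1)[C@H](OCc3ccccc3)[C@H]2c1c(OCc3ccccc3)cc(OCc3ccccc3)c2c1O[C@H](c1ccc(OCc3ccccc3)c(OCc3ccccc3)c1)[C@@H](OCc3ccccc3)C2 | intermediate
20 | epigallocatechin-(4β→8)-catechin, (2R,3R,4R)-4-[(2R,3S)-2-(3,4-dihydroxyphenyl)-3,5,7-trihydroxychroman-8-yl]-2-(3,4,5-trihydroxyphenyl)chroman-3,5,7-triol (CNP0225927.1) | Oc1cc(O)c2c(c1)O[C@H](c1cc(O)c(O)c(O)c1)[C@H](O)[C@H]2c1c(O)cc(O)c2c1O[C@H](c1ccc(O)c(O)c1)[C@@H](O)C2 | target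

Total step count: 13.
Longest linear sequence: 10 steps (steps 1–7, then 11–13); the catechin branch (steps 8–10) joins at step 11.

Steps most likely to fail

1. Step 12 (cationic ring closure). What may go wrong:
- capture of the cation by the tribenzyloxyphenyl ring or by a second molecule;
- proton loss from C3 to an enol ether;
- attack syn to the C3 benzyloxy group;
- acid-induced heterolysis of the newly formed interflavan bond.

The fallback reverses the order in which the two aryl bonds at C4 are made. It sets out from aldehyde 11 (with 13 as source of the nucleophile) and returns at 19. Lewis-acid-mediated intramolecular Friedel–Crafts hydroxyalkylation of 11 (TMSOTf or SnCl4, CH2Cl2, −78 °C) closes ring C first and gives 3,5,7,3′,4′,5′-hexa-O-benzyl-epigallocatechin-4-ol F1. Compound 13 is O-benzylated (NaH, BnBr, DMF) to 3,5,7,3′,4′-penta-O-benzyl-(+)-catechin F2. The established Lewis-acid-promoted condensation of the flavan-4-ol with an excess of F2 (TMSOTf, CH2Cl2, −78 °C, best done with F2 present so that F1 is ionised and captured as it forms) then makes the C4–C8′ bond. Attack occurs anti to the C3 benzyloxy group of the 2,3-cis flavan-4-yl cation and gives 19.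

2. Step 3 (Mitsunobu etherification). What may go wrong:
- loss of stereochemical integrity through ion-pair (SN1-type) substitution at the electron-rich benzylic centre;
- low conversion because the carbinol is flanked by the aryl and dioxolane groups.

The fallback replaces inversion by a retentive C–O coupling on the epimeric carbinol. It sets out from 5 (the unseparated carbinol mixture from step 2 serves equally) and returns at 7. Dess–Martin oxidation gives [(R)-2,2-dimethyl-1,3-dioxolan-4-yl][3,4,5-tris(benzyloxy)phenyl]methanone F3. Felkin–Anh-controlled reduction with L-Selectride (THF, −78 °C) should give (R)-[(R)-2,2-dimethyl-1,3-dioxolan-4-yl][3,4,5-tris(benzyloxy)phenyl]methanol F4, the syn carbinol. Commercial 5-bromoresorcinol is benzylated (BnBr, K2CO3, DMF) to 1,3-bis(benzyloxy)-5-bromobenzene F5. Palladium-catalysed C–O cross-coupling of F4 with F5 (bulky biarylphosphine ligand, Cs2CO3, toluene, 90 °C) forms the aryl ether with retention, because the carbinol C–O bond is never broken, and gives 7.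

3. Step 11 (aryllithium addition). What may go wrong:
- deprotonation of the aldehyde α-carbon by the organolithium, followed by β-elimination of the aryloxide or epimerisation at C3;
- sluggish addition of the doubly ortho-substituted nucleophile.

The fallback changes the electrophile to a less acidic acyl donor and reaches the carbinol by acylation and reduction. It sets out from 11 and returns at 17. Pinnick oxidation (NaClO2, NaH2PO4, 2-methyl-2-butene) gives (2S,3R)-2-(benzyloxy)-3-[3,5-bis(benzyloxy)phenoxy]-3-[3,4,5-tris(benzyloxy)phenyl]propanoic acid F6. Amide coupling with N,O-dimethylhydroxylamine hydrochloride (EDC, HOBt, i-Pr2NEt) gives the corresponding N-methoxy-N-methylamide F7. Acylation of aryllithium 16 with F7 (THF, −78 °C) gives (2S,3R)-2-(benzyloxy)-3-[3,5-bis(benzyloxy)phenoxy]-1-(3,5,7,3′,4′-penta-O-benzylcatechin-8-yl)-3-[3,4,5-tris(benzyloxy)phenyl]propan-1-one F8. Hydride reduction (NaBH4, THF/MeOH, or LiAlH4 at −78 °C) gives 17; either carbinol epimer serves.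

Further compounds
F1 | step 12 | (2R,3R)-3,5,7-tris(benzyloxy)-2-[3,4,5-tris(benzyloxy)phenyl]chroman-4-ol (3,5,7,3′,4′,5′-hexa-O-benzyl-epigallocatechin-4-ol, C4 epimers) | c1ccccc1COc1cc(OCc3ccccc3)c2c(c1)O[C@H](c1cc(OCc3ccccc3)c(OCc3ccccc3)c(OCc3ccccc3)c1)[C@H](OCc3ccccc3)C2O
F2 | step 12 | 3,5,7,3′,4′-penta-O-benzyl-(+)-catechin | c1c(OCc3ccccc3)cc(OCc3ccccc3)c2c1O[C@H](c1ccc(OCc3ccccc3)c(OCc3ccccc3)c1)[C@@H](OCc3ccccc3)C2
F3 | step 3 | [(R)-2,2-dimethyl-1,3-dioxolan-4-yl][3,4,5-tris(benzyloxy)phenyl]methanone | O=C(c1cc(OCc2ccccc2)c(OCc2ccccc2)c(OCc2ccccc2)c1)[C@H]1COC(C)(C)O1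
F4 | step 3 | (R)-[(R)-2,2-dimethyl-1,3-dioxolan-4-yl][3,4,5-tris(benzyloxy)phenyl]methanol (syn carbinol) | O[C@H](c1cc(OCc2ccccc2)c(OCc2ccccc2)c(OCc2ccccc2)c1)[C@H]1COC(C)(C)O1
F5 | step 3 | 1,3-bis(benzyloxy)-5-bromobenzene | Brc1cc(OCc2ccccc2)cc(OCc2ccccc2)c1
F6 | step 11 | (2S,3R)-2-(benzyloxy)-3-[3,5-bis(benzyloxy)phenoxy]-3-[3,4,5-tris(benzyloxy)phenyl]propanoic acid | c1ccccc1COc1cc(OCc3ccccc3)cc(c1)O[C@H](c1cc(OCc3ccccc3)c(OCc3ccccc3)c(OCc3ccccc3)c1)[C@H](OCc3ccccc3)C(=O)O
F7 | step 11 | (2S,3R)-2-(benzyloxy)-3-[3,5-bis(benzyloxy)phenoxy]-N-methoxy-N-methyl-3-[3,4,5-tris(benzyloxy)phenyl]propanamide | c1ccccc1COc1cc(OCc3ccccc3)cc(c1)O[C@H](c1cc(OCc3ccccc3)c(OCc3ccccc3)c(OCc3ccccc3)c1)[C@H](OCc3ccccc3)C(=O)N(C)OC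
F8 | step 11 | (2S,3R)-2-(benzyloxy)-3-[3,5-bis(benzyloxy)phenoxy]-1-(3,5,7,3′,4′-penta-O-benzylcatechin-8-yl)-3-[3,4,5-tris(benzyloxy)phenyl]propan-1-one | c1ccccc1COc1cc(OCc3ccccc3)cc(c1)O[C@H](c1cc(OCc3ccccc3)c(OCc3ccccc3)c(OCc3ccccc3)c1)[C@H](OCc3ccccc3)C(=O)c1c(OCc3ccccc3)cc(OCc3ccccc3)c2c1O[C@H](c1ccc(OCc3ccccc3)c(OCc3ccccc3)c1)[C@@H](OCc3ccccc3)C2
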